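At late times the product in a flask is the sum of what each earlier stretch made, so its excess E, left-handed product over right-handed, is the mean of the stretches' excesses weighted by the product each made. Amber, which changes temperature at 5.0 min, is such a flask. In each flask the solid reagent feeds partner, partner turns each substrate into the product of its hand, and the racemization catalyst interconverts the substrates.

| flask | left-handed substrate | right-handed substrate | solid reagent | racemization catalyst | temperature | remark | time |
|---|---|---|---|---|---|---|---|
| delta | 0.20 M | 0.20 M | 0.29 M | 10 mM | 5 °C | run made earlier |  |
| alpha | 0.20 M | 0.20 M | 0.66 M | 10 mM | 27 °C | run made earlier |  |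
| blue | 0.20 M | 0.20 M | 0.440 M | 10 mM | −5 °C |  | 10 min |
| amber | 0.20 M | 0.20 M | 0.440 M | 10 mM |  | at −5 °C until 5.0 min, from then on at 35 °C | 10 min |
| ochre | 0.20 M | 0.20 M | 0.440 M | 10 mM | 15 °C |  | 10 min |
| violet | 0.20 M | 0.20 M | 0.440 M | 10 mM | 35 °C |  | 10 min |

- delta (time / min: left-handed product / %, right-handed product / %): 0.200: 0.9, 0; 0.667: 0, 0.2; 1.00: 1.1, 0.4; 1.50: 2.0, 0; 2.50: 3.0, 0.8; 3.00: 3.7, 0; 4.00: 3.7, 1.0
- alpha (time / s: left-handed product / %, right-handed product / %): 10.0: 0, 0.9; 12.0: 0.9, 0.6; 20.0: 1.1, 0.9; 30.0: 1.5, 1.1; 50.0: 3.1, 1.5; 80.0: 4.1, 1.3

(scatter of a reading: 0.5 percentage points)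

- the flask that comes out highest in excess of left-handed product over right-handed product, or "all alike" when all lie within 1.5 percentage points (blue / amber / ochre / violet / all alike)
- excess of left-handed product over right-handed product at the end, blue
- excess of left-handed product over right-handed product at the end, amber
- excess of left-handed product over right-handed product at the end, ochre
- excess of left-handed product over right-handed product at the end, violet

- partner is single-handed; left-handed substrate and right-handed substrate are mirror images of each other, charged as a racemate, each of them at the stated concentration
- given per volume of solution although it is solid: solid reagent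
- at the start none of the solid reagent is in solution
- an excess is the difference of the two amounts in percent of their sum
- an excess is below zero if the other one leads
- the handed part of partner does not stay in what it makes, so the products of the two hands are mirror images too

My estimate is that weight. I replace each curve by its mean rate, total product over time at the last reading: r_d = 0.0118 min⁻¹ in delta and r_a = 0.0405 min⁻¹ in alpha. Setting aside their different charges of solid reagent, I take the rate as exponential in temperature, so I estimate that amber's warm stretch runs at g = 9.49 times its cold one. Its warm share, the fraction w of amber's product made after the change, is then by this estimate 90.5%. Amber's excess should be w of violet's plus the rest of blue's.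

The forecast puts blue highest, with blue 63%, amber 42%, ochre 52% and violet 36%: “Amber makes most of its product in the warm half, so it lands near violet, slightly higher.” My weight on the forecast's blue and violet gives amber 38.6%, which is lower than the forecast's own 42%.

The flasks give blue 87.5%, amber 47.1%, ochre 70.0% and violet 43.3%, so blue is highest.

    left-handed substrate + racemization catalyst ⇌ right-handed substrate + racemization catalyst, rate k1*[racemization catalyst]*[left-handed substrate] forward; the back reaction follows from the equilibrium constant (k = 0.610 M⁻¹ s⁻¹, Ea = 43.0 kJ mol⁻¹)
    partner + left-handed substrate → left-handed product (k = 0.150 M⁻¹ s⁻¹, Ea = 41.0 kJ mol⁻¹)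
    partner + right-handed substrate → right-handed product (k = 0.0550 M⁻¹ s⁻¹, Ea = 71.0 kJ mol⁻¹)
    solid reagent ⇌ partner, rate k4*(cs4 - [partner]) while solid is left; crystals form when [partner] > cs4 (solubility = 13.0 mM, k = 0.320 s⁻¹)
    partner → decomposition product (k = 4.20 × 10⁻⁶ s⁻¹, Ea = 104 kJ mol⁻¹)
    (constants at 35 °C)

Amber ends at 47.1%, higher than violet by 3.8 percentage points. At the change of temperature amber holds 2.74% of product, and at the end 31.9%. Putting w on violet's 43.3% and the rest on blue's 87.5% gives 47.5%, with amber at 47.1%.

The numbers in the tables stem from a simulated flask on assumed constants; scatter was added.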